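**Retrosynthetic overview**
1. Target ⇐ double angeloylation of the 6,11-diol ⇐ desilylation ⇐ ring-closing metathesis (C1=C10, Z) of a diene on a trans-butanolide; the ten-membered ring is formed last.
2. C11 quaternary centre ⇐ enolate hydroxylation, silylation, then enolate methylation anti to the C7 substituent.
3. Butanolide (C8) ⇐ Brown methallylation/lactonisation ⇐ D-proline cross-aldol (C6, C7) of methyl 4-oxobutanoate with an epoxy aldehyde.
4. Epoxy aldehyde ⇐ glycol cleavage ⇐ hydroxyl-directed (threo) epoxidation ⇐ ketoreductase reduction of a 2-oxo-3-enoate (first stereocentre) ⇐ hex-5-en-1-yne + diethyl oxalate.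
5. Ring order: oxirane (step 4) → γ-lactone (step 9) → cyclodecene (step 13).

Assumption: compounds 1, 4, 11 and 23 are bought. Germacrane numbering is used for the ring compounds and in the Why lines: C1=C10 (C10 bears C14), C4 (bears C15), C5, C6, C7, C8, C9; C11 (bears C13); C12 is the lactone carbonyl, closed onto O at C8.

**Step 1**
Reactants: 1 hex-5-en-1-yne
Product: 3 (1E)-1-iodo-2-methylhexa-1,5-diene, via alkenylalane 2 (not isolated)
Conditions: Me3Al (2 eq), Cp2ZrCl2 (0.2 eq), CH2Cl2, 0 °C→rt; then I2, THF, −30→0 °C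
Reagents that add atoms: trimethylaluminium, C[Al](C)C; iodine, II
Why: Negishi zirconium-catalysed syn-methylalumination of the terminal alkyne followed by iodinolysis with retention gives the E-iodide, the isolated alkene being inert.

**Step 2**
Reactants: 3 (1E)-1-iodo-2-methylhexa-1,5-diene; 4 diethyl oxalate
Product: 6 ethyl (3E)-4-methyl-2-oxoocta-3,7-dienoate, via vinyllithium 5 (not isolated)
Conditions: t-BuLi (2.05 eq), Et2O, −78 °C; cannulated into 4 (3 eq), Et2O, −78 °C; H2O quench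
Reagents that add atoms: none
Why: Iodine–lithium exchange proceeds with retention of alkene geometry, and mono-acylation by excess oxalate (stable tetrahedral adduct at −78 °C) gives the 2-oxo ester.

**Step 3**
Reactants: 6 ethyl (3E)-4-methyl-2-oxoocta-3,7-dienoate
Product: 7 ethyl (2S,3E)-2-hydroxy-4-methylocta-3,7-dienoate
Conditions: (S)-selective ketoreductase (NADPH-dependent), NADP+ (cat.), iPrOH (10 vol%), KH2PO4/K2HPO4 buffer pH 7, 30 °C
Reagents that add atoms: none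
Why: Enzymatic asymmetric carbonyl reduction by a ketoreductase delivers hydride to one face of the activated 2-oxo ester, setting the first stereocentre (S) with isopropanol recycling the cofactor.

**Step 4**
Reactants: 7 ethyl (2S,3E)-2-hydroxy-4-methylocta-3,7-dienoate
Product: 8 ethyl (2S)-2-[(2S,3S)-3-(but-3-en-1-yl)-3-methyloxiran-2-yl]-2-hydroxyacetate
Conditions: mCPBA (1.05 eq), NaHCO3, CH2Cl2, −10→0 °C; minor diastereomer removed by chromatography
Reagents that add atoms: meta-chloroperbenzoic acid, OOC(=O)c1cccc(Cl)c1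
Why: In this Henbest hydroxyl-directed epoxidation, A(1,3) strain from the cis-methyl holds the carbinol C–H in the alkene plane, so oxygen is delivered on the OH face to give the threo epoxy alcohol (4S,5S); the terminal alkene is far less reactive.

**Step 5**
Reactants: 8 ethyl (2S)-2-[(2S,3S)-3-(but-3-en-1-yl)-3-methyloxiran-2-yl]-2-hydroxyacetate
Product: 9 (1R)-1-[(2S,3S)-3-(but-3-en-1-yl)-3-methyloxiran-2-yl]ethane-1,2-diol
Conditions: NaBH4, EtOH, 0 °C→rt
Reagents that add atoms: none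
Why: Borohydride reduction of the hydroxyl-activated ester gives the 1,2-diol without touching the epoxide or any stereocentre.

**Step 6**
Reactants: 9 (1R)-1-[(2S,3S)-3-(but-3-en-1-yl)-3-methyloxiran-2-yl]ethane-1,2-diol
Product: 10 (2R,3S)-3-(but-3-en-1-yl)-3-methyloxirane-2-carbaldehyde
Conditions: NaIO4, THF/pH 7 buffer, 0 °C; used crude
Reagents that add atoms: none
Why: Malaprade glycol cleavage turns the relay carbinol into the C6 aldehyde and leaves the enantiopure trisubstituted epoxide (C4, C5).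

**Step 7**
Reactants: 10 (2R,3S)-3-(but-3-en-1-yl)-3-methyloxirane-2-carbaldehyde; 11 methyl 4-oxobutanoate
Product: 12 methyl (3R,4S)-4-[(2S,3S)-3-(but-3-en-1-yl)-3-methyloxiran-2-yl]-3-formyl-4-hydroxybutanoate
Conditions: D-proline (20 mol%), DMF, 4 °C, 11 added by syringe pump over 24 h
Reagents that add atoms: none
Why: In this proline-catalysed enamine cross-aldol (List–Houk transition state) the non-enolisable epoxy aldehyde is the acceptor, D-proline gives the anti aldol (C6 S, C7), and this is matched with Felkin–Anh attack anti to the epoxide C–O bond (erythro at C5/C6).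

**Step 8**
Reactants: 12 methyl (3R,4S)-4-[(2S,3S)-3-(but-3-en-1-yl)-3-methyloxiran-2-yl]-3-formyl-4-hydroxybutanoate
Product: 13 methyl (3R,4S)-4-[(2S,3S)-3-(but-3-en-1-yl)-3-methyloxiran-2-yl]-3-formyl-4-[(triethylsilyl)oxy]butanoate
Conditions: Et3SiCl, imidazole, DMF, 0 °C
Reagents that add atoms: chlorotriethylsilane, CC[Si](Cl)(CC)CC
Why: Silyl ether formation under non-Lewis-acidic conditions protects the C6 hydroxyl without epoxide opening, β-elimination or epimerisation at C7.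

**Step 9**
Reactants: 13 methyl (3R,4S)-4-[(2S,3S)-3-(but-3-en-1-yl)-3-methyloxiran-2-yl]-3-formyl-4-[(triethylsilyl)oxy]butanoate
Product: 15 (4S,5R)-4-{(S)-[(2S,3S)-3-(but-3-en-1-yl)-3-methyloxiran-2-yl][(triethylsilyl)oxy]methyl}-5-(2-methylprop-2-en-1-yl)oxolan-2-one, via hydroxy ester 14 (not isolated)
Conditions: pre-formed, filtered B-(2-methylallyl)diisopinocampheylborane [from (+)-Ipc2BOMe, (−)-α-pinene series] (1.5 eq), Et2O, −78 °C; pH 7 buffer, MeOH, 30% H2O2, 0 °C→rt; then toluene, DMAP (cat.), 50 °C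
Reagents that add atoms: B-(2-methylallyl)diisopinocampheylborane, CC(=C)CB([C@H]1C[C@H]2C[C@@H]([C@@H]1C)C2(C)C)[C@H]1C[C@H]2C[C@@H]([C@@H]1C)C2(C)C
Why: Brown asymmetric allylboration through a chair Zimmerman–Traxler transition state sets C8 (R) under reagent control, matched with the Felkin preference of the α-branched aldehyde, and the γ-hydroxy ester then lactonises to the trans-butanolide.

**Step 10**
Reactants: 15 (4S,5R)-4-{(S)-[(2S,3S)-3-(but-3-en-1-yl)-3-methyloxiran-2-yl][(triethylsilyl)oxy]methyl}-5-(2-methylprop-2-en-1-yl)oxolan-2-one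
Product: 17 (3S,4S,5R)-4-{(S)-[(2S,3S)-3-(but-3-en-1-yl)-3-methyloxiran-2-yl][(triethylsilyl)oxy]methyl}-3-hydroxy-5-(2-methylprop-2-en-1-yl)oxolan-2-one, via potassium enolate 16 (not isolated)
Conditions: KN(SiMe3)2 (1.2 eq), THF, −78 °C; 3-phenyl-2-(phenylsulfonyl)oxaziridine (1.5 eq), −78 °C; AcOH quench
Reagents that add atoms: 3-phenyl-2-(phenylsulfonyl)oxaziridine, O=S(=O)(c1ccccc1)N1OC1c1ccccc1
Why: Davis enolate oxidation puts the oxygen on C11, mainly anti to the C7 substituent; this configuration is erased at the enolate stage of step 12, so either epimer is usable.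

**Step 11**
Reactants: 17 (3S,4S,5R)-4-{(S)-[(2S,3S)-3-(but-3-en-1-yl)-3-methyloxiran-2-yl][(triethylsilyl)oxy]methyl}-3-hydroxy-5-(2-methylprop-2-en-1-yl)oxolan-2-one
Product: 18 (3S,4S,5R)-4-{(S)-[(2S,3S)-3-(but-3-en-1-yl)-3-methyloxiran-2-yl][(triethylsilyl)oxy]methyl}-5-(2-methylprop-2-en-1-yl)-3-[(triethylsilyl)oxy]oxolan-2-one
Conditions: Et3SiCl, imidazole, DMAP (cat.), DMF, rt
Reagents that add atoms: chlorotriethylsilane, CC[Si](Cl)(CC)CC
Why: Silyl ether formation masks the C11 hydroxyl for the enolate step; using the same silyl group on both oxygens makes any silyl migration from step 10 harmless.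

**Step 12**
Reactants: 18 (3S,4S,5R)-4-{(S)-[(2S,3S)-3-(but-3-en-1-yl)-3-methyloxiran-2-yl][(triethylsilyl)oxy]methyl}-5-(2-methylprop-2-en-1-yl)-3-[(triethylsilyl)oxy]oxolan-2-one
Product: 20 (3R,4S,5R)-4-{(S)-[(2S,3S)-3-(but-3-en-1-yl)-3-methyloxiran-2-yl][(triethylsilyl)oxy]methyl}-3-methyl-5-(2-methylprop-2-en-1-yl)-3-[(triethylsilyl)oxy]oxolan-2-one, via lithium enolate 19 (not isolated)
Conditions: LiN(iPr)2 (1.3 eq), THF, −78 °C; MeI (5 eq), DMPU, −78→−40 °C
Reagents that add atoms: iodomethane, CI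
Why: In this enolate alkylation of the five-membered α-silyloxy lactone, methyl iodide enters anti to the bulky C7 substituent, so the methyl is trans and the oxygen cis to it (C11 R).

**Step 13**
Reactants: 20 (3R,4S,5R)-4-{(S)-[(2S,3S)-3-(but-3-en-1-yl)-3-methyloxiran-2-yl][(triethylsilyl)oxy]methyl}-3-methyl-5-(2-methylprop-2-en-1-yl)-3-[(triethylsilyl)oxy]oxolan-2-one
Product: 21 (1(10)Z,4S,5S,6S,7S,8R,11R)-4,5-epoxy-6,11-bis[(triethylsilyl)oxy]germacr-1(10)-en-12,8-olide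
Conditions: second-generation Grubbs catalyst RuCl2(=CHPh)(PCy3)(1,3-dimesitylimidazolidin-2-ylidene) (10 mol%), 1,4-benzoquinone (20 mol%), toluene (1 mM), 80 °C
Reagents that add atoms: none
Why: Ring-closing metathesis of the monosubstituted and 1,1-disubstituted alkenes is driven by loss of ethene, pre-organised by the trans-butanolide and trans-epoxide, and expected to give the less strained Z alkene in the ten-membered ring.

**Step 14**
Reactants: 21 (1(10)Z,4S,5S,6S,7S,8R,11R)-4,5-epoxy-6,11-bis[(triethylsilyl)oxy]germacr-1(10)-en-12,8-olide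
Product: 22 (1(10)Z,4S,5S,6S,7R,8R,11R)-4,5-epoxy-6,11-dihydroxygermacr-1(10)-en-12,8-olide
Conditions: Bu4NF/AcOH (1:1, 3 eq), THF, 0 °C→rt
Reagents that add atoms: none
Why: Buffered fluoride desilylation frees both alcohols near neutral pH, avoiding acid-induced transannular epoxide opening and base-induced translactonisation (the C7 descriptor changes by CIP priority only).

**Step 15**
Reactants: 22 (1(10)Z,4S,5S,6S,7R,8R,11R)-4,5-epoxy-6,11-dihydroxygermacr-1(10)-en-12,8-olide; 23 angelic anhydride [(Z)-2-methylbut-2-enoic anhydride]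
Product: 25 (1(10)Z,4S,5S,6S,7S,8R,11R)-6,11-bis(angeloyloxy)-4,5-epoxygermacr-1(10)-en-12,8-olide (target), via 6-monoangelate 24 (not isolated)
Conditions: 23 (4 eq), THF, −78 °C; LiN(SiMe3)2 (2.4 eq) added dropwise, −78→−20 °C; NaHCO3 quench
Reagents that add atoms: none
Why: Alkoxide acylation by the anhydride without a nucleophilic catalyst esterifies first the secondary then the tertiary hydroxyl, each trapped as it forms, with no Z→E isomerisation to tiglate.

**Compound list**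
1 | hex-5-en-1-yne | C#CCCC=C | starting material
2 | dimethyl[(1E)-2-methylhexa-1,5-dien-1-yl]alumane | C[Al](C)/C=C(\C)CCC=C | intermediate
3 | (1E)-1-iodo-2-methylhexa-1,5-diene | I/C=C(\C)CCC=C | intermediate
4 | diethyl oxalate | CCOC(=O)C(=O)OCC | starting material
5 | [(1E)-2-methylhexa-1,5-dien-1-yl]lithium | [Li]/C=C(\C)CCC=C | intermediate
6 | ethyl (3E)-4-methyl-2-oxoocta-3,7-dienoate | CCOC(=O)C(=O)/C=C(\C)CCC=C | intermediate
7 | ethyl (2S,3E)-2-hydroxy-4-methylocta-3,7-dienoate | CCOC(=O)[C@@H](O)/C=C(\C)CCC=C | intermediate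
8 | ethyl (2S)-2-[(2S,3S)-3-(but-3-en-1-yl)-3-methyloxiran-2-yl]-2-hydroxyacetate | CCOC(=O)[C@@H](O)[C@@H]1O[C@@]1(C)CCC=C | intermediate
9 | (1R)-1-[(2S,3S)-3-(but-3-en-1-yl)-3-methyloxiran-2-yl]ethane-1,2-diol | OC[C@@H](O)[C@@H]1O[C@@]1(C)CCC=C | intermediate
10 | (2R,3S)-3-(but-3-en-1-yl)-3-methyloxirane-2-carbaldehyde | O=C[C@@H]1O[C@@]1(C)CCC=C | intermediate
11 | methyl 4-oxobutanoate | COC(=O)CCC=O | starting material
12 | methyl (3R,4S)-4-[(2S,3S)-3-(but-3-en-1-yl)-3-methyloxiran-2-yl]-3-formyl-4-hydroxybutanoate | COC(=O)C[C@@H](C=O)[C@H](O)[C@@H]1O[C@@]1(C)CCC=C | intermediate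
13 | methyl (3R,4S)-4-[(2S,3S)-3-(but-3-en-1-yl)-3-methyloxiran-2-yl]-3-formyl-4-[(triethylsilyl)oxy]butanoate | COC(=O)C[C@@H](C=O)[C@H](O[Si](CC)(CC)CC)[C@@H]1O[C@@]1(C)CCC=C | intermediate
14 | methyl (3S,4R)-3-{(S)-[(2S,3S)-3-(but-3-en-1-yl)-3-methyloxiran-2-yl][(triethylsilyl)oxy]methyl}-4-hydroxy-6-methylhept-6-enoate | COC(=O)C[C@@H]([C@H](O)CC(C)=C)[C@H](O[Si](CC)(CC)CC)[C@@H]1O[C@@]1(C)CCC=C | intermediate
15 | (4S,5R)-4-{(S)-[(2S,3S)-3-(but-3-en-1-yl)-3-methyloxiran-2-yl][(triethylsilyl)oxy]methyl}-5-(2-methylprop-2-en-1-yl)oxolan-2-one | C=C(C)C[C@H]1OC(=O)C[C@@H]1[C@H](O[Si](CC)(CC)CC)[C@@H]2O[C@@]2(C)CCC=C | intermediate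
16 | potassium enolate of 15 (deprotonated at lactone C-3) | C=C(C)C[C@H]1OC([O-])=C[C@@H]1[C@H](O[Si](CC)(CC)CC)[C@@H]2O[C@@]2(C)CCC=C.[K+] | intermediate
17 | (3S,4S,5R)-4-{(S)-[(2S,3S)-3-(but-3-en-1-yl)-3-methyloxiran-2-yl][(triethylsilyl)oxy]methyl}-3-hydroxy-5-(2-methylprop-2-en-1-yl)oxolan-2-one | C=C(C)C[C@H]1OC(=O)[C@@H](O)[C@@H]1[C@H](O[Si](CC)(CC)CC)[C@@H]2O[C@@]2(C)CCC=C | intermediate
18 | (3S,4S,5R)-4-{(S)-[(2S,3S)-3-(but-3-en-1-yl)-3-methyloxiran-2-yl][(triethylsilyl)oxy]methyl}-5-(2-methylprop-2-en-1-yl)-3-[(triethylsilyl)oxy]oxolan-2-one | C=C(C)C[C@H]1OC(=O)[C@@H](O[Si](CC)(CC)CC)[C@@H]1[C@H](O[Si](CC)(CC)CC)[C@@H]2O[C@@]2(C)CCC=C | intermediate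
19 | lithium enolate of 18 (deprotonated at lactone C-3) | C=C(C)C[C@H]1OC([O-])=C(O[Si](CC)(CC)CC)[C@@H]1[C@H](O[Si](CC)(CC)CC)[C@@H]2O[C@@]2(C)CCC=C.[Li+] | intermediate
20 | (3R,4S,5R)-4-{(S)-[(2S,3S)-3-(but-3-en-1-yl)-3-methyloxiran-2-yl][(triethylsilyl)oxy]methyl}-3-methyl-5-(2-methylprop-2-en-1-yl)-3-[(triethylsilyl)oxy]oxolan-2-one | C=C(C)C[C@H]1OC(=O)[C@](C)(O[Si](CC)(CC)CC)[C@@H]1[C@H](O[Si](CC)(CC)CC)[C@@H]2O[C@@]2(C)CCC=C | intermediate
21 | (1(10)Z,4S,5S,6S,7S,8R,11R)-4,5-epoxy-6,11-bis[(triethylsilyl)oxy]germacr-1(10)-en-12,8-olide | CC[Si](CC)(CC)O[C@H]1[C@@H]2[C@@H](C/C(C)=C\CC[C@]3(C)O[C@@H]13)OC(=O)[C@]2(C)O[Si](CC)(CC)CC | intermediate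
22 | (1(10)Z,4S,5S,6S,7R,8R,11R)-4,5-epoxy-6,11-dihydroxygermacr-1(10)-en-12,8-olide | O[C@H]1[C@@H]2[C@@H](C/C(C)=C\CC[C@]3(C)O[C@@H]13)OC(=O)[C@]2(C)O | intermediate
23 | angelic anhydride, (Z)-2-methylbut-2-enoic anhydride | C/C=C(/C)C(=O)OC(=O)/C(C)=C\C | starting material
24 | (1(10)Z,4S,5S,6S,7S,8R,11R)-6-angeloyloxy-4,5-epoxy-11-hydroxygermacr-1(10)-en-12,8-olide | C/C=C(/C)C(=O)O[C@H]1[C@@H]2[C@@H](C/C(C)=C\CC[C@]3(C)O[C@@H]13)OC(=O)[C@]2(C)O | intermediate
25 | (1(10)Z,4S,5S,6S,7S,8R,11R)-6,11-bis(angeloyloxy)-4,5-epoxygermacr-1(10)-en-12,8-olide | C/C=C(/C)C(=O)O[C@H]1[C@@H]2[C@@H](C/C(C)=C\CC[C@]3(C)O[C@@H]13)OC(=O)[C@]2(C)OC(=O)/C(C)=C\C | target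

**Step count**
Total steps: 15. Longest linear sequence: 15 (from 1).

**Steps most likely to fail, with fallbacks**

Step 13 (ring-closing metathesis to a trisubstituted alkene in a ten-membered ring; oligomers or the E isomer are possible). The fallback sets out from 15 and closes the ring before the C11 centre and its silyl ether are built. Metathesis of 15 under the step 13 conditions gives (1(10)Z,4S,5S,6S,7S,8R)-4,5-epoxy-6-[(triethylsilyl)oxy]-13-norgermacr-1(10)-en-12,8-olide F4. KN(SiMe3)2 and the Davis oxaziridine give the (11S)-11-hydroxy derivative of F4, F5. Et3SiCl/imidazole gives the (11S)-6,11-bis(triethylsilyl) ether F6. LiN(iPr)2/MeI then methylates C11 from the face of H-7, anti to the C6–C7 ring bond, and the route is rejoined at 21.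

Step 7 (cross-aldol with an untested epoxy-aldehyde acceptor; self-aldol of 11 or low dr). The fallback sets out from 10 and uses a substrate-controlled boron aldol. S-phenyl 4-methoxy-4-oxobutanethioate F1 is enolised with (c-C6H11)2BCl/Et3N (Et2O, −78 °C, E-enol borinate) and added to 10. The anti, Felkin adduct is methyl (3R,4S)-4-[(2S,3S)-3-(but-3-en-1-yl)-3-methyloxiran-2-yl]-4-hydroxy-3-[(phenylsulfanyl)carbonyl]butanoate F2. Et3SiCl/imidazole gives its 4-triethylsilyl ether F3. iBu2AlH (1.1 eq, CH2Cl2, −78 °C) reduces the thioester to the aldehyde, and the route is rejoined at 13.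

Step 15 (acylation of the tertiary C11 hydroxyl on a base-sensitive epoxy-germacrenolide; translactonisation or transannular reactions may compete). The fallback sets out from 20 and installs the esters before ring closure. Bu4NF/AcOH gives (3R,4R,5R)-4-{(S)-[(2S,3S)-3-(but-3-en-1-yl)-3-methyloxiran-2-yl](hydroxy)methyl}-3-hydroxy-3-methyl-5-(2-methylprop-2-en-1-yl)oxolan-2-one F7. On this robust monocycle, 23 with LiN(SiMe3)2 (or more forcing acylation) gives the bis-angelate (3R,4S,5R)-diene F8. Ring-closing metathesis with the step 13 catalyst (angelate alkenes are inert) then rejoins the route at 25.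

**Further compounds**
F1 | step 7 | S-phenyl 4-methoxy-4-oxobutanethioate | COC(=O)CCC(=O)Sc1ccccc1
F2 | step 7 | methyl (3R,4S)-4-[(2S,3S)-3-(but-3-en-1-yl)-3-methyloxiran-2-yl]-4-hydroxy-3-[(phenylsulfanyl)carbonyl]butanoate | COC(=O)C[C@@H](C(=O)Sc1ccccc1)[C@H](O)[C@@H]1O[C@@]1(C)CCC=C
F3 | step 7 | methyl (3R,4S)-4-[(2S,3S)-3-(but-3-en-1-yl)-3-methyloxiran-2-yl]-3-[(phenylsulfanyl)carbonyl]-4-[(triethylsilyl)oxy]butanoate | COC(=O)C[C@@H](C(=O)Sc1ccccc1)[C@H](O[Si](CC)(CC)CC)[C@@H]1O[C@@]1(C)CCC=C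
F4 | step 13 | (1(10)Z,4S,5S,6S,7S,8R)-4,5-epoxy-6-[(triethylsilyl)oxy]-13-norgermacr-1(10)-en-12,8-olide | CC[Si](CC)(CC)O[C@H]1[C@@H]2[C@@H](C/C(C)=C\CC[C@]3(C)O[C@@H]13)OC(=O)C2
F5 | step 13 | (1(10)Z,4S,5S,6S,7S,8R,11S)-4,5-epoxy-11-hydroxy-6-[(triethylsilyl)oxy]-13-norgermacr-1(10)-en-12,8-olide | CC[Si](CC)(CC)O[C@H]1[C@@H]2[C@@H](C/C(C)=C\CC[C@]3(C)O[C@@H]13)OC(=O)[C@H]2O
F6 | step 13 | (1(10)Z,4S,5S,6S,7S,8R,11S)-4,5-epoxy-6,11-bis[(triethylsilyl)oxy]-13-norgermacr-1(10)-en-12,8-olide | CC[Si](CC)(CC)O[C@H]1[C@@H]2[C@@H](C/C(C)=C\CC[C@]3(C)O[C@@H]13)OC(=O)[C@H]2O[Si](CC)(CC)CC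
F7 | step 15 | (3R,4R,5R)-4-{(S)-[(2S,3S)-3-(but-3-en-1-yl)-3-methyloxiran-2-yl](hydroxy)methyl}-3-hydroxy-3-methyl-5-(2-methylprop-2-en-1-yl)oxolan-2-one | C=C(C)C[C@H]1OC(=O)[C@](C)(O)[C@@H]1[C@H](O)[C@@H]2O[C@@]2(C)CCC=C
F8 | step 15 | (3R,4S,5R)-3-angeloyloxy-4-{(S)-angeloyloxy[(2S,3S)-3-(but-3-en-1-yl)-3-methyloxiran-2-yl]methyl}-3-methyl-5-(2-methylprop-2-en-1-yl)oxolan-2-one | C=C(C)C[C@H]1OC(=O)[C@](C)(OC(=O)/C(C)=C\C)[C@@H]1[C@H](OC(=O)/C(C)=C\C)[C@@H]2O[C@@]2(C)CCC=C
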